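## Structural features

Pleiogenone A is a single carbocycle, a cyclohex-3-en-2-one (ring atoms C1–C6, C2 the ketone, C3=C4 the alkene). Its quaternary carbinol C1 carries an unbranched seventeen-carbon chain with one (Z)-alkene between C8′ and C9′. Three oxygenated stereocentres stand in a row: C1 (R, tertiary OH), C6 (R, secondary OH) and C5 (S, secondary allylic OH). The C1 and C6 hydroxyls are cis, and the C5 hydroxyl is trans to the one at C6. The fragile elements are the tertiary α-ketol (C1/C2), the γ-hydroxy enone (C5 with C2–C4), the β-hydroxy ketone relation of C6–OH to C2=O (dehydration), and the isolated (Z)-alkene, which rules out hydrogenation, unselective epoxidants and long exposure to chain-carrying radicals. The real difficulty is C1: a fully substituted carbinol between two oxygenated carbons, with no hydrogen through which its configuration could be corrected later, to be set in the absolute sense. The key step exploits the latent mirror plane through C1 and C4 of 4-alkyl-4-hydroxycyclohexa-2,5-dienone: the arms C1–C2=C3 and C1–C6=C5 are enantiotopic, so delivering oxygen from the C1 hydroxyl to C6 fixes C1 and C6 together, cis by necessity. The price is that the dienone carbonyl sits at C4, so the route must afterwards oxygenate C5 and move the carbonyl oxygen from C4 to C2.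

## Logic of the disconnections

**21 ⇒ 20.** The O1/O6 isopropylidene bridge and the O5 silyl group are removed. Three hydroxyls must be silent while C2 is oxidised, and O5 must be distinguishable from O2, since both are secondary allylic hydroxyls at that stage. The gain is that 20 has no free hydroxyl and no β-hydroxy ketone. The forward step must be one acidic hydrolysis that the enone, the tertiary ketol and the chain alkene tolerate.

**20 ⇒ 19 ⇒ 17 ⇒ 16.** The C2 carbonyl is traced to a C2 carbinol (19), the C2–O bond with the C3=C4 alkene to a C2–C3 epoxide beside a C4 ketone (17), and that epoxide to the C2=C3 enone (16). This 1,3-transposition is needed because the desymmetrisation leaves the carbonyl at C4. The gain is that 16 has the oxygen pattern of the desymmetrised dienone plus one oxygen at C5. The forward steps need a nucleophilic epoxidant (an electrophilic one would find the chain alkene), a base mild enough not to expel O6 from the β-position, and they leave the C2 configuration free because it is erased.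

**16 ⇒ 14 ⇒ 13.** The C5–O bond is cut. C5 is α to a carbonyl only while the ketone is at C4, so it must be oxygenated before the transposition, and enolisation can only go towards C5 because C1 is quaternary. The gain is that 13 has two stereocentres only. The oxidant must choose the silyl enol ether over two other alkenes and attack anti to O6, and the silyl group should end on O5.

**13 ⇒ 11.** The isopropylidene bridge is exchanged back to a phenylboron bridge. The B–O and B–C bonds would not survive the dioxirane, alkaline peroxide and hydrazine used later. There is no gain in complexity; the cut only connects to the key step. The forward step must release the β-hydroxy ketone diol without dehydrating it.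

**11 ⇒ 8 + 9.** The C6–O bond is cut and the boron bridge opened. Both stereocentres disappear, and 8 is achiral, stable and one oxidation away from a phenol. The forward step must select one of two enantiotopic alkenes under catalyst control.

**8 ⇒ 7 ⇒ 6.** The C1–O bond is cut (oxidative dearomatisation), and the phenol is traced to its silyl ether, which the organometallic step requires. The gain is a plain para-alkylphenol. The oxidant must spare the chain alkene and water must enter para.

**6 ⇒ 2 + 3, 2 ⇒ 1.** The bond between the aromatic carbon and C1′ is cut. C2–C18 of oleic acid are exactly the seventeen-carbon chain with the alkene in the right place and geometry, so a decarboxylative coupling installs it in one step. The gain is two commercial building blocks (1 and 3). The alkyl radical must couple faster than it is reduced, and the alkene must keep its geometry.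

## Other disconnections considered

**Alternative 1:** The cut is the simultaneous removal of the C2–O and C5–O bonds, after the cis C1/C6 diol has been traced to a microbial ipso,ortho-dihydroxylation product of benzoate.
- Forward: A1, (1S,2R)-1,2-dihydroxycyclohexa-3,5-diene-1-carboxylic acid, would be converted into the diene acetonide A2 by ketalisation and elaboration of the carboxyl carbon into C1′ of the chain. Singlet oxygen (O2, light, 5,10,15,20-tetraphenylporphyrin) would add [4+2] across C2 and C5 anti to the dioxolane to give endoperoxide A3. Base-induced Kornblum–DeLaMare fragmentation and acetonide hydrolysis would finish.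
- In favour: the (1S,2R) configuration of A1 maps onto C1 and C6 of the target. The cycloaddition sets C5–O trans to C6–O and supplies C2–O and the C3=C4 alkene in one step.
- Where it is better: the absolute configuration comes from an enzyme instead of a catalyst whose sense must be verified, and only two steps follow the key step, with no carbonyl transposition.
- Against: a carboxyl on a quaternary carbinol must be turned into CH2–C16 with a (Z)-alkene while an acid-sensitive, aromatisation-prone cyclohexadiene is present. Singlet oxygen also undergoes the ene reaction with the chain alkene. The fragmentation must remove the hydrogen at C2, next to the quaternary centre, and not the more accessible one at C5. A1 is a fermentation product and not a catalogue chemical.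
- Comparison: on structure both plans give the cis C1/C6 pair, but the chosen plan attaches the chain to a robust arene before any sensitive group exists. On mechanism the cycloaddition is substrate-controlled and predictable in facial sense, whereas its two chemoselectivity and regioselectivity questions have no obvious control element. On step count the alternative could be equal or slightly shorter if the chain can be attached in three steps or fewer.

**Alternative 2:** The cut is the C1–C6 bond (α-ketol retron).
- Forward: the oleoyl cyclopentenol A4 would be heated with Al(OiPr)3. In the aluminium chelate of the carbinol oxygen and the acyl carbonyl, the silyloxy-bearing ring carbon C6 shifts from the carbinol carbon (future C2) to the acyl carbon (C1). The ring expands to give 5,6-bis-O-silyl pleiogenone A, A5, and desilylation would finish.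
- In favour: ring strain relief and conjugation of the new C2 ketone with C3=C4 drive the shift. The quaternary carbinol, the ring and the enone appear in one step in the final oxidation state.
- Where it is better: all eighteen carbons of oleic acid are used, since the carboxyl carbon becomes C1, whereas the chosen plan discards it as CO2. The endgame is a single deprotection.
- Against: A4 needs three stereocentres, including a tertiary carbinol cis to the neighbouring silyloxy group (the geometry analysis of the chelated shift requires this for the correct C1 configuration). That means its own multistep synthesis and a face-selective addition of an oleoyl anion equivalent. The alkenyl carbon C3 can migrate in competition with C6. The shift is reversible. A5 is a β-silyloxy ketone exposed to a hot Lewis acid.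
- Comparison: on structure the alternative is more convergent, but the stereochemical burden moves into the precursor. On mechanism the C1 configuration rests on substrate control only, whereas in the chosen plan it can be inverted by taking the other catalyst enantiomer. On step count the overall length is expected to be equal or longer because of A4.

**Alternative 3:** The cut is the C1–C2 bond.
- Forward: the keto aldehyde A6, with a trans-acetonide on O5/O6, would be treated with a triazolium precatalyst such as cis-2-(pentafluorophenyl)-5a,10b-dihydro-4H,6H-indeno[2,1-b][1,2,4]triazolo[4,3-d][1,4]oxazin-2-ium tetrafluoroborate (one enantiomer, as required to give A7) and base. The Breslow intermediate at the C2 aldehyde adds to the C1 ketone and closes the six-membered acyloin A7. Dehydrogenation to the C3=C4 enone and acetonide hydrolysis would follow.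
- In favour: intramolecular aldehyde–ketone benzoin closure to six-membered tertiary acyloins is a dependable reaction class. The trans C5/C6 diol can come from acyclic asymmetric synthesis of known absolute sense.
- Where it is equal or better: the ketone is formed directly at C2 next to the carbinol, so no carbonyl transposition is needed.
- Against: the closure builds a trans-fused dioxolane. The C1 configuration needs catalyst and substrate to act in the same direction. The C6 hydrogen, α to the ketone and α to oxygen, can epimerise under the basic conditions. Making A6 requires either a dihydroxylation that avoids the chain alkene or a late chain introduction. A ketone-to-enone dehydrogenation is still required.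
- Comparison: on structure the alternative spends its effort on an acyclic precursor with two stereocentres, whereas the chosen plan starts the stereochemistry from an achiral dienone. On mechanism both depend on an organocatalyst to set C1, and the chosen plan has the tether as an additional, geometric guarantee of the cis C1/C6 relation. On step count the alternative is expected to be longer.

Key step: step 5

Assumption on the chemistry: the (1R,2R) thiourea is taken to select the alkene arm that leads to (3aR,7aS)-11, by analogy with acyclic γ-hydroxy enones; should the sense prove opposite, the (1S,2R→1S,2S) enantiomer, i.e. the (1S,2S) catalyst, takes its place with nothing else changed.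

## Route

Step 1
Reactants: 1 oleic acid
Product: 2 1,3-dioxoisoindolin-2-yl (Z)-octadec-9-enoate
Conditions: N-hydroxyphthalimide, N,N'-diisopropylcarbodiimide, 4-(dimethylamino)pyridine (cat.), CH2Cl2, rt
Reagents that add atoms: N-hydroxyphthalimide, ON1C(=O)c2ccccc2C1=O
Why: Carbodiimide (Steglich-type) esterification of an unhindered acid with an acidic N-hydroxy imide; the product is the redox-active ester needed for decarboxylative coupling and the alkene is untouched.

Step 2
Reactants: 2 1,3-dioxoisoindolin-2-yl (Z)-octadec-9-enoate; 3 (4-bromophenoxy)(tert-butyl)dimethylsilane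
Product: 6 tert-butyl{4-[(Z)-heptadec-8-enyl]phenoxy}dimethylsilane, via arylmagnesium bromide 4 (not isolated), via arylzinc chloride 5 (not isolated)
Conditions: 3, Mg, LiCl, THF, rt; ZnCl2, THF; then 2, NiCl2(dme) (20 mol%), 4,4'-di-tert-butyl-2,2'-bipyridine (40 mol%), THF/DMF, rt
Reagents that add atoms: none
Why: Decarboxylative Negishi-type arylation of a redox-active ester: electron transfer from low-valent nickel releases CO2, phthalimide anion and the primary heptadec-8-enyl radical, which is captured at arylnickel and reductively eliminated. The radical centre is seven carbons from the alkene, so neither cyclisation nor loss of the Z geometry is expected.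

Step 3
Reactants: 6 tert-butyl{4-[(Z)-heptadec-8-enyl]phenoxy}dimethylsilane
Product: 7 4-[(Z)-heptadec-8-enyl]phenol
Conditions: Bu4NF, THF, 0 °C; aq. NH4Cl
Reagents that add atoms: none
Why: Fluoride-induced cleavage of an aryl silyl ether; no other group in 6 responds to fluoride.

Step 4
Reactants: 7 4-[(Z)-heptadec-8-enyl]phenol
Product: 8 4-[(Z)-heptadec-8-enyl]-4-hydroxycyclohexa-2,5-dien-1-one
Conditions: PhI(OAc)2, MeCN/H2O, 0 °C
Reagents that add atoms: water, O
Why: Oxidative dearomatisation of a para-alkylphenol by trivalent iodine: ligand exchange at iodine, loss of iodobenzene and capture of the electron-poor ring by water at the alkyl-bearing para carbon give the para-quinol. An unactivated chain alkene is not attacked by the reagent in the absence of strong acid.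

Step 5
Reactants: 8 4-[(Z)-heptadec-8-enyl]-4-hydroxycyclohexa-2,5-dien-1-one; 9 phenylboronic acid
Product: 11 (3aR,7aS)-7a-[(Z)-heptadec-8-enyl]-2-phenyl-3a,7a-dihydro-1,3,2-benzodioxaborol-5(4H)-one, via quinol phenylboronic hemiester 10 (not isolated)
Conditions: 9 (1.3 equiv), 1-[3,5-bis(trifluoromethyl)phenyl]-3-[(1R,2R)-2-(dimethylamino)cyclohexyl]thiourea (15 mol%), 4 Å molecular sieves, toluene, rt
Reagents that add atoms: none
Why: The tertiary hydroxyl of 8 condenses reversibly with 9 (the sieves take up the water) to give hemiester 10, whose remaining B–OH is a poor nucleophile on its own. Coordination of the catalyst's dimethylamino group to boron makes that oxygen nucleophilic while the thiourea N–H pair binds the dienone carbonyl, so the addition is an intramolecular oxa-Michael reaction, the amine-thiourea boronate oxa-Michael of γ-hydroxy enones applied to a para-quinol. The oxygen attacks C6 and closes the dioxaborolane in the 5-exo-trig mode, and the enolate is then protonated at C5. The C6 stereocentre is controlled by the tether, because a five-membered O–B–O bridge can span C1 and C6 only on one face (cis fusion). The C1 stereocentre arises from the choice between the enantiotopic C5=C6 and C2=C3 alkenes and is controlled by the catalyst, both centres being set in the same event. The only selectivity required is therefore enantiotopic-group selection, since both β-carbons are constitutionally equivalent and only the cis ring can form. A second addition to the remaining enone cannot occur because no B–OH is left, and the chain alkene is inert.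

Step 6
Reactants: 11 (3aR,7aS)-7a-[(Z)-heptadec-8-enyl]-2-phenyl-3a,7a-dihydro-1,3,2-benzodioxaborol-5(4H)-one
Product: 13 (3aR,7aS)-7a-[(Z)-heptadec-8-enyl]-2,2-dimethyl-3a,7a-dihydro-1,3-benzodioxol-5(4H)-one, via cis-diol 12 (not isolated)
Conditions: pinacol, CH2Cl2, rt; then 2,2-dimethoxypropane, pyridinium p-toluenesulfonate (cat.), rt
Reagents that add atoms: 2,2-dimethoxypropane, COC(C)(C)OC
Why: Boronate transesterification to the more stable pinacol ester frees diol 12, which is trapped at once as the isopropylidene ketal (acid-catalysed transketalisation) before the β-hydroxy ketone can dehydrate. No stereocentre is touched, and the ketal, unlike the boronate, withstands the oxidants and hydrazine that follow.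

Step 7
Reactants: 13 (3aR,7aS)-7a-[(Z)-heptadec-8-enyl]-2,2-dimethyl-3a,7a-dihydro-1,3-benzodioxol-5(4H)-one
Product: 14 tert-butyl{[(3aR,7aS)-7a-[(Z)-heptadec-8-enyl]-2,2-dimethyl-3a,7a-dihydro-1,3-benzodioxol-5-yl]oxy}dimethylsilane
Conditions: tBuMe2SiOTf, Et3N, CH2Cl2, −78 → 0 °C
Reagents that add atoms: tert-butyldimethylsilyl trifluoromethanesulfonate, CC(C)(C)[Si](C)(C)OS(=O)(=O)C(F)(F)F
Why: Soft enolisation (silyl triflate with amine base) gives the 2-silyloxy diene; only C5 carries enolisable hydrogen because C1 is quaternary. No free enolate is formed, which avoids β-elimination of the C6 oxygen.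

Step 8
Reactants: 14 tert-butyl{[(3aR,7aS)-7a-[(Z)-heptadec-8-enyl]-2,2-dimethyl-3a,7a-dihydro-1,3-benzodioxol-5-yl]oxy}dimethylsilane
Product: 16 (3aR,4R,7aS)-4-(tert-butyldimethylsilyloxy)-7a-[(Z)-heptadec-8-enyl]-2,2-dimethyl-3a,7a-dihydro-1,3-benzodioxol-5(4H)-one, via silyloxy epoxide 15 (not isolated)
Conditions: dimethyldioxirane (1.05 equiv, acetone), CH2Cl2, −78 °C; then pyridinium p-toluenesulfonate (cat.), −78 → 0 °C
Reagents that add atoms: dimethyldioxirane, CC1(C)OO1
Why: Rubottom oxidation: at −78 °C the dioxirane epoxidises the electron-rich enol ether alkene far faster than the enone or the chain alkene, and it approaches the convex face anti to the C6 oxygen and the dioxolane, which sets C5 with its oxygen trans to C6–O. Acid-promoted opening of 15 at C4 and 1,4-silyl shift to the new C5 oxygen should deliver the C5 hydroxyl already protected.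

Step 9
Reactants: 16 (3aR,4R,7aS)-4-(tert-butyldimethylsilyloxy)-7a-[(Z)-heptadec-8-enyl]-2,2-dimethyl-3a,7a-dihydro-1,3-benzodioxol-5(4H)-one
Product: 17 C2–C3 epoxide of 16 (epoxide oxygen anti to the dioxolane)
Conditions: 30% aq. H2O2, NaOH (cat.), MeOH, 0 °C
Reagents that add atoms: hydrogen peroxide, OO
Why: Weitz–Scheffer nucleophilic epoxidation: hydroperoxide adds to C2 and the enolate closes on oxygen, a pathway open only to the electron-poor alkene, so the chain alkene is spared. Attack anti to the pseudoaxial C1–O bond is expected, but the epoxide configuration is of no consequence because C3 becomes trigonal in step 10 and C2 in step 11.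

Step 10
Reactants: 17 C2–C3 epoxide of 16 (epoxide oxygen anti to the dioxolane)
Product: 19 (3aS,4R,7S,7aR)-7-(tert-butyldimethylsilyloxy)-3a-[(Z)-heptadec-8-enyl]-2,2-dimethyl-3a,4,7,7a-tetrahydro-1,3-benzodioxol-4-ol, via epoxy hydrazone 18 (not isolated)
Conditions: N2H4·H2O, AcOH, MeOH, 0 °C → rt
Reagents that add atoms: none
Why: Wharton transposition: hydrazone 18 opens the epoxide to an alkenyl diazene, which loses N2 to leave the C3=C4 alkene and the C2 hydroxyl with the epoxide C–O bond retained. The silyl ether and the ketal are stable to buffered hydrazine.

Step 11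
Reactants: 19 (3aS,4R,7S,7aR)-7-(tert-butyldimethylsilyloxy)-3a-[(Z)-heptadec-8-enyl]-2,2-dimethyl-3a,4,7,7a-tetrahydro-1,3-benzodioxol-4-ol
Product: 20 (3aR,7S,7aR)-7-(tert-butyldimethylsilyloxy)-3a-[(Z)-heptadec-8-enyl]-2,2-dimethyl-7,7a-dihydro-1,3-benzodioxol-4(3aH)-one
Conditions: Dess–Martin periodinane, NaHCO3, CH2Cl2, 0 °C → rt
Reagents that add atoms: none
Why: Dess–Martin oxidation of the only free hydroxyl, a secondary allylic alcohol, gives the C2 ketone conjugated with C3=C4; buffering protects the ketal and the reagent does not touch alkenes.

Step 12
Reactants: 20 (3aR,7S,7aR)-7-(tert-butyldimethylsilyloxy)-3a-[(Z)-heptadec-8-enyl]-2,2-dimethyl-7,7a-dihydro-1,3-benzodioxol-4(3aH)-one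
Product: 21 pleiogenone A, (4S,5R,6R)-6-[(Z)-heptadec-8-enyl]-4,5,6-trihydroxycyclohex-2-en-1-one
Conditions: CF3CO2H/H2O (4:1), 0 °C → rt
Reagents that add atoms: none
Why: Acid hydrolysis of the isopropylidene ketal and acid solvolysis of the secondary silyl ether in one operation. Ionisation at C1 or C5 is disfavoured because either cation would be adjacent to or conjugated with the carbonyl, so the three stereocentres are not at risk.

## Compound list

1 | oleic acid | CCCCCCCC/C=C\CCCCCCCC(=O)O | starting material
2 | 1,3-dioxoisoindolin-2-yl (Z)-octadec-9-enoate | CCCCCCCC/C=C\CCCCCCCC(=O)ON1C(=O)c2ccccc2C1=O | intermediate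
3 | (4-bromophenoxy)(tert-butyl)dimethylsilane | CC(C)(C)[Si](C)(C)Oc1ccc(Br)cc1 | starting material
4 | [4-(tert-butyldimethylsilyloxy)phenyl]magnesium bromide | CC(C)(C)[Si](C)(C)Oc1ccc([Mg]Br)cc1 | intermediate
5 | [4-(tert-butyldimethylsilyloxy)phenyl]zinc chloride | CC(C)(C)[Si](C)(C)Oc1ccc([Zn]Cl)cc1 | intermediate
6 | tert-butyl{4-[(Z)-heptadec-8-enyl]phenoxy}dimethylsilane | CCCCCCCC/C=C\CCCCCCCc1ccc(O[Si](C)(C)C(C)(C)C)cc1 | intermediate
7 | 4-[(Z)-heptadec-8-enyl]phenol | CCCCCCCC/C=C\CCCCCCCc1ccc(O)cc1 | intermediate
8 | 4-[(Z)-heptadec-8-enyl]-4-hydroxycyclohexa-2,5-dien-1-one | CCCCCCCC/C=C\CCCCCCCC1(O)C=CC(=O)C=C1 | intermediate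
9 | phenylboronic acid | OB(O)c1ccccc1 | starting material
10 | 4-[(Z)-heptadec-8-enyl]-4-{[hydroxy(phenyl)boranyl]oxy}cyclohexa-2,5-dien-1-one | CCCCCCCC/C=C\CCCCCCCC1(OB(O)c2ccccc2)C=CC(=O)C=C1 | intermediate
11 | (3aR,7aS)-7a-[(Z)-heptadec-8-enyl]-2-phenyl-3a,7a-dihydro-1,3,2-benzodioxaborol-5(4H)-one | CCCCCCCC/C=C\CCCCCCC[C@]1(O2)C=CC(=O)C[C@H]1OB2c3ccccc3 | intermediate
12 | (4S,5R)-4-[(Z)-heptadec-8-enyl]-4,5-dihydroxycyclohex-2-en-1-one | CCCCCCCC/C=C\CCCCCCC[C@]1(O)C=CC(=O)C[C@H]1O | intermediate
13 | (3aR,7aS)-7a-[(Z)-heptadec-8-enyl]-2,2-dimethyl-3a,7a-dihydro-1,3-benzodioxol-5(4H)-one | CCCCCCCC/C=C\CCCCCCC[C@]1(O2)C=CC(=O)C[C@H]1OC2(C)C | intermediate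
14 | tert-butyl{[(3aR,7aS)-7a-[(Z)-heptadec-8-enyl]-2,2-dimethyl-3a,7a-dihydro-1,3-benzodioxol-5-yl]oxy}dimethylsilane | CCCCCCCC/C=C\CCCCCCC[C@]1(O2)C=CC(O[Si](C)(C)C(C)(C)C)=C[C@H]1OC2(C)C | intermediate
15 | C4–C5 epoxide of 14, epoxide oxygen anti to the dioxolane | CCCCCCCC/C=C\CCCCCCC[C@]1(O2)C=C[C@]3(O[Si](C)(C)C(C)(C)C)O[C@@H]3[C@H]1OC2(C)C | intermediate
16 | (3aR,4R,7aS)-4-(tert-butyldimethylsilyloxy)-7a-[(Z)-heptadec-8-enyl]-2,2-dimethyl-3a,7a-dihydro-1,3-benzodioxol-5(4H)-one | CCCCCCCC/C=C\CCCCCCC[C@]1(O2)C=CC(=O)[C@H](O[Si](C)(C)C(C)(C)C)[C@H]1OC2(C)C | intermediate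
17 | C2–C3 epoxide of 16, epoxide oxygen anti to the dioxolane | CCCCCCCC/C=C\CCCCCCC[C@]1(O2)[C@@H]3O[C@@H]3C(=O)[C@H](O[Si](C)(C)C(C)(C)C)[C@H]1OC2(C)C | intermediate
18 | hydrazone of 17 at C4 (C=N geometry not defined) | CCCCCCCC/C=C\CCCCCCC[C@]1(O2)[C@@H]3O[C@@H]3C(=NN)[C@H](O[Si](C)(C)C(C)(C)C)[C@H]1OC2(C)C | intermediate
19 | (3aS,4R,7S,7aR)-7-(tert-butyldimethylsilyloxy)-3a-[(Z)-heptadec-8-enyl]-2,2-dimethyl-3a,4,7,7a-tetrahydro-1,3-benzodioxol-4-ol | CCCCCCCC/C=C\CCCCCCC[C@]1(O2)[C@H](O)C=C[C@H](O[Si](C)(C)C(C)(C)C)[C@H]1OC2(C)C | intermediate
20 | (3aR,7S,7aR)-7-(tert-butyldimethylsilyloxy)-3a-[(Z)-heptadec-8-enyl]-2,2-dimethyl-7,7a-dihydro-1,3-benzodioxol-4(3aH)-one | CCCCCCCC/C=C\CCCCCCC[C@]1(O2)C(=O)C=C[C@H](O[Si](C)(C)C(C)(C)C)[C@H]1OC2(C)C | intermediate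
21 | pleiogenone A, (4S,5R,6R)-6-[(Z)-heptadec-8-enyl]-4,5,6-trihydroxycyclohex-2-en-1-one | CCCCCCCC/C=C\CCCCCCC[C@]1(O)C(=O)C=C[C@H](O)[C@H]1O | target

## Step count and least certain steps

Total step count: 12. Longest linear sequence: 12 steps (from 1; building block 3 enters at step 2).

**Step 5 (key step).** The most likely failure is insufficient discrimination between the two enantiotopic alkenes. The catalyst must read a difference at a carbonyl remote from the bulky tertiary boronate. An uncatalysed or amine-only background addition, and reversal of the oxa-Michael step, would both erode the enantiomeric purity. The sense of induction also has to be confirmed, by chiral analysis at the stage of 13.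

Fallback, setting out from 8 and coming back at 12: a chiral Brønsted acid acetalisation/oxa-Michael cascade. Compound 8 and acetaldehyde, with (R)-3,3'-bis(2,4,6-triisopropylphenyl)-1,1'-binaphthyl-2,2'-diyl hydrogen phosphate (or its enantiomer) in CH2Cl2 over molecular sieves, should form the hemiacetal on the tertiary hydroxyl. This adds to C6 in the same 5-exo sense to give (3aR,7aS)-7a-[(Z)-heptadec-8-enyl]-2-methyl-3a,7a-dihydro-1,3-benzodioxol-5(4H)-one F1 (either epimer at the acetal carbon serves). Dilute aqueous HCl in THF would hydrolyse the acetal to 12, which is ketalised to 13 under the second set of conditions of step 6. The tether and the activation mode both change (hemiacetal and ion-pairing acid instead of boronate and amine-thiourea).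

**Step 4.** The most likely failure is loss of material through competing ortho attack, phenoxy radical coupling and over-oxidation. The very lipophilic phenol is also poorly soluble in aqueous acetonitrile, and water capture at the para position is then slow.

Fallback, setting out from 7 and coming back at 8: dearomatisation by singlet oxygen. KHSO5 (as 2KHSO5·KHSO4·K2SO4) and NaHCO3 in MeCN/H2O generate singlet oxygen in the dark. It adds to the phenolate much faster than to a cis-dialkyl alkene and should give 4-[(Z)-heptadec-8-enyl]-4-hydroperoxycyclohexa-2,5-dien-1-one F2. Dimethyl sulfide then reduces F2 to 8.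

**Step 8.** Three processes can go wrong.
- Epoxidation of the chain alkene if the temperature is allowed to rise.
- Poor facial selectivity at C5 if the conformer with a pseudoaxial chain takes part.
- Loss of the silyl group to adventitious water during the rearrangement instead of its transfer to O5.

Fallback, setting out from 13 and coming back at 16: direct hydroxylation of the lithium enolate. LiN(SiMe3)2 in THF at −78 °C, then 3-phenyl-2-(phenylsulfonyl)oxaziridine, an aprotic oxidant that does not epoxidise alkenes, should give (3aR,4R,7aS)-7a-[(Z)-heptadec-8-enyl]-4-hydroxy-2,2-dimethyl-3a,7a-dihydro-1,3-benzodioxol-5(4H)-one F3. Silylation with tBuMe2SiOTf and 2,6-lutidine then gives 16.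

**Step 10.** The most likely failure is slow hydrazone formation at a ketone flanked by the epoxide and the silyloxy carbon. Elimination towards an azoalkene and unproductive decomposition of the alkenyl diazene can then take over.

Fallback, setting out from 17 and coming back at 19: the radical alternative to the Wharton reaction. NaBH4 in MeOH at −20 °C should give the C4 alcohol of 17, epoxy alcohol F4 (hydride anti to the epoxide and silyloxy group expected; the C4 configuration is irrelevant). 1,1'-Thiocarbonyldiimidazole with 4-(dimethylamino)pyridine gives its O-(imidazol-1-ylthiocarbonyl) derivative F5. Bu3SnH with Et3B and air in toluene at rt generates the C4 radical, which opens the adjacent epoxide at the C3–O bond; the resulting C2 alkoxy radical takes hydrogen from the stannane to give 19 with the same C2 configuration. The low temperature is chosen to limit stannyl-radical isomerisation of the chain alkene.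

## Further compounds

F1 | step 5 | (3aR,7aS)-7a-[(Z)-heptadec-8-enyl]-2-methyl-3a,7a-dihydro-1,3-benzodioxol-5(4H)-one (acetal carbon as formed, not defined) | CCCCCCCC/C=C\CCCCCCC[C@]1(O2)C=CC(=O)C[C@H]1OC2C
F2 | step 4 | 4-[(Z)-heptadec-8-enyl]-4-hydroperoxycyclohexa-2,5-dien-1-one | CCCCCCCC/C=C\CCCCCCCC1(OO)C=CC(=O)C=C1
F3 | step 8 | (3aR,4R,7aS)-7a-[(Z)-heptadec-8-enyl]-4-hydroxy-2,2-dimethyl-3a,7a-dihydro-1,3-benzodioxol-5(4H)-one | CCCCCCCC/C=C\CCCCCCC[C@]1(O2)C=CC(=O)[C@H](O)[C@H]1OC2(C)C
F4 | step 10 | C4 alcohol of 17 (epoxy alcohol, hydroxyl syn to the epoxide) | CCCCCCCC/C=C\CCCCCCC[C@]1(O2)[C@@H]3O[C@@H]3[C@H](O)[C@H](O[Si](C)(C)C(C)(C)C)[C@H]1OC2(C)C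
F5 | step 10 | O-(imidazol-1-ylthiocarbonyl) derivative of F4 | CCCCCCCC/C=C\CCCCCCC[C@]1(O2)[C@@H]3O[C@@H]3[C@H](OC(=S)n4ccnc4)[C@H](O[Si](C)(C)C(C)(C)C)[C@H]1OC2(C)C
A1 | alternative 1 | (1S,2R)-1,2-dihydroxycyclohexa-3,5-diene-1-carboxylic acid | OC(=O)[C@]1(O)C=CC=C[C@H]1O
A2 | alternative 1 | (3aS,7aR)-3a-[(Z)-heptadec-8-enyl]-2,2-dimethyl-3a,7a-dihydro-1,3-benzodioxole | CCCCCCCC/C=C\CCCCCCC[C@]1(O2)C=CC=C[C@H]1OC2(C)C
A3 | alternative 1 | C2,C5-endoperoxide of A2, peroxide bridge anti to the dioxolane | CCCCCCCC/C=C\CCCCCCC[C@]1(O2)[C@H]3C=C[C@H](OO3)[C@H]1OC2(C)C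
A4 | alternative 2 | (Z)-1-[(1S,4S,5R)-4,5-bis(tert-butyldimethylsilyloxy)-1-hydroxycyclopent-2-en-1-yl]octadec-9-en-1-one | CCCCCCCC/C=C\CCCCCCCC(=O)[C@]1(O)C=C[C@H](O[Si](C)(C)C(C)(C)C)[C@H]1O[Si](C)(C)C(C)(C)C
A5 | alternative 2 | 5,6-bis-O-(tert-butyldimethylsilyl) pleiogenone A | CCCCCCCC/C=C\CCCCCCC[C@]1(O)C(=O)C=C[C@H](O[Si](C)(C)C(C)(C)C)[C@H]1O[Si](C)(C)C(C)(C)C
A6 | alternative 3 | 3-{(4S,5R)-2,2-dimethyl-5-[(Z)-octadec-9-enoyl]-1,3-dioxolan-4-yl}propanal | CCCCCCCC/C=C\CCCCCCCC(=O)[C@@H]1OC(C)(C)O[C@H]1CCC=O
A7 | alternative 3 | 2-[(Z)-heptadec-8-enyl]-2-hydroxycyclohexanone with trans-fused 5,6-O-isopropylidene | CCCCCCCC/C=C\CCCCCCC[C@]1(O)C(=O)CC[C@H](O2)[C@H]1OC2(C)C
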